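## Retrosynthetic overview

1. Numbering (1-benzoxepine): O1, C2(H)CH2Br, C3(Me)=C4H, C5H2, C5a(H), C6Me2, C7(H)Br, C8H2, C9H2, C9a(Me)O. Palisadin B ⇐ primary alcohol (Appel) ⇐ 2-methylidene oxepene (hydroboration sets C2) ⇐ α,β-unsaturated ε-lactone (Tebbe methylenation).
2. C7–Br ⇐ axial C7–OH (Appel, inversion) ⇐ C7 ketone. Ring B ⇐ ring-closing metathesis of the C9a methacrylate with the C5a allyl arm (forms C3=C4).
3. C9a–O ⇐ C9a–CHO (Baeyer–Villiger, retention). Ring A ⇐ one catalytic enantioselective Diels–Alder reaction that forms C9–C9a and C5a–C6 from an achiral 2-silyloxydiene (C6–C9) and an achiral E enal (C9a, C5a, allyl arm).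
4. Enabling feature: in ring A the brominated C7 and the oxygenated quaternary C9a stand 1,4, the gem-dimethyl C6 is next to C5a–H, and 9a-Me/5a-H are trans. This is the "para" adduct of a 2-oxygenated 1,1-dimethylbutadiene with an E, α-methyl trisubstituted enal; C5a and C9a set there then relay C7 and C2.
5. Ring order: carbocyclic ring A first ([4+2]), oxepene ring B second (metathesis).

Key step: step 4

Remark (assumption): the sense of induction in step 4 is taken from the formyl C–H···O binding model for 2-substituted enals, on which the (R)-diphenylprolinol-derived cation is expected to expose the required enal face; if the first adduct proved antipodal, the (S)-catalyst would replace it with no other change.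
Remark (assumption): 4-methylpent-1-en-3-one is treated as a stabilised catalogue chemical; it is otherwise one MnO2 oxidation from commercial 4-methylpent-1-en-3-ol.

## Route

Step 1
Reactants: 1 prop-2-yn-1-ol; 2 3-bromoprop-1-ene (allyl bromide)
Product: 4 (E)-2-methylhexa-2,5-dien-1-ol, via alkenylalane 3 (not isolated)
Conditions: Me3Al (3 equiv), Cp2ZrCl2 (25 mol%), (CH2Cl)2, 0 °C → rt; then 2, Pd(PPh3)4 (3 mol%, zerovalent palladium), THF, rt; aq. HCl
Reagents that add atoms: trimethylaluminium, C[Al](C)C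
Why: Zirconium-catalysed syn-carboalumination puts methyl on the internal and aluminium on the terminal alkyne carbon, and palladium-catalysed cross-coupling of the alkenylalane with the allylic bromide proceeds with retention, which should fix the E alkene (methyl cis to the allyl group).

Step 2
Reactants: 4 (E)-2-methylhexa-2,5-dien-1-ol
Product: 5 (E)-2-methylhexa-2,5-dienal
Conditions: activated MnO2 (excess), CH2Cl2, rt
Reagents that add atoms: none
Why: Allylic alcohol oxidation on manganese dioxide is neutral and non-enolising, so the skipped diene should not move into conjugation and the E geometry is kept.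

Step 3
Reactants: 6 4-methylpent-1-en-3-one
Product: 7 triisopropyl[(4-methylpenta-1,3-dien-3-yl)oxy]silane
Conditions: TIPSOTf, Et3N, CH2Cl2, 0 °C
Reagents that add atoms: triisopropylsilyl trifluoromethanesulfonate, CC(C)[Si](C(C)C)(C(C)C)OS(=O)(=O)C(F)(F)F
Why: Soft enolisation and O-silylation; the isopropyl methine is the only enolisable position, so a single cross-conjugated 2-silyloxydiene should form.

Step 4
Reactants: 5 (E)-2-methylhexa-2,5-dienal; 7 triisopropyl[(4-methylpenta-1,3-dien-3-yl)oxy]silane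
Product: 9 (1S,2R)-1,3,3-trimethyl-4-oxo-2-(prop-2-en-1-yl)cyclohexane-1-carbaldehyde (ring methyl cis to allyl, formyl trans to allyl), via silyl enol ether cycloadduct 8 (not isolated)
Conditions: (R)-3,3-diphenyl-1-(o-tolyl)tetrahydro-1H,3H-pyrrolo[1,2-c][1,3,2]oxazaborole (20 mol%) + HNTf2 (18 mol%), CH2Cl2, −78 → −40 °C; then 1 M HCl, THF, 0 °C → rt
Reagents that add atoms: none
Why: The cationic oxazaborolidinium binds the formyl oxygen of s-trans 5, and 7 adds in a concerted but strongly asynchronous [4+2] cycloaddition in which the C5a–C6 bond (enal β-carbon to the nucleophilic CMe2 terminus) runs ahead of the C9–C9a bond (diene CH2 to enal α-carbon). The closest known reaction type is the oxazaborolidinium-catalysed Diels–Alder reaction of 2-silyloxybuta-1,3-dienes with 2-methyl enals, and Lewis-acid cycloadditions of 1,1-dimethyl-2-silyloxydienes with hindered enones show that a fully substituted diene terminus is tolerated. Ring A is closed by intermolecular [4+2] cycloaddition, both σ bonds formed suprafacially on each partner. The new stereocentres C9a (Me/CHO) and C5a (H/allyl) are fixed relative to each other by the E geometry of 5 (methyl and allyl cis, hence 9a-Me and 5a-H trans), and absolutely by the catalyst, which must deliver the diene to the C2-Si/C3-Re face of 5. The required "para" regiochemistry (silyloxy carbon 1,4 to the formyl-bearing carbon) is secured by the polarisation of both partners and by avoidance of vicinal quaternary centres; the conjugated alkene is chosen over the isolated allyl alkene by Lewis-acid activation, and endo/exo selectivity is irrelevant because each diene terminus carries two identical substituents. Acidic work-up should hydrolyse the silyl enol ether to the C7 ketone.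

Step 5
Reactants: 9 (1S,2R)-1,3,3-trimethyl-4-oxo-2-(prop-2-en-1-yl)cyclohexane-1-carbaldehyde
Product: 11 (3S,4S)-4-hydroxy-2,2,4-trimethyl-3-(prop-2-en-1-yl)cyclohexan-1-one, via formate ester 10 (not isolated)
Conditions: mCPBA (1.2 equiv), CH2Cl2, 0 °C; aqueous wash; then K2CO3 (cat.), MeOH, 0 °C
Reagents that add atoms: 3-chloroperoxybenzoic acid, OOC(=O)c1cccc(Cl)c1
Why: Baeyer–Villiger oxidation of an aldehyde whose carbon substituent is tertiary: the quaternary carbon should migrate in preference to hydride and with retention, the formyl group reacting faster than the hindered ketone or the monosubstituted alkene; methanolysis of the formate releases the tertiary alcohol.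

Step 6
Reactants: 11 (3S,4S)-4-hydroxy-2,2,4-trimethyl-3-(prop-2-en-1-yl)cyclohexan-1-one; 12 methacrylic anhydride
Product: 13 (1S,2S)-1,3,3-trimethyl-4-oxo-2-(prop-2-en-1-yl)cyclohexyl 2-methylprop-2-enoate
Conditions: 12 (3 equiv), Sc(OTf)3 (5 mol%), BHT (cat.), MeCN, −20 °C
Reagents that add atoms: none
Why: Scandium-triflate-catalysed acylation with an anhydride esterifies tertiary alcohols under non-basic conditions, so the enolisable ketone should stay untouched.

Step 7
Reactants: 13 (1S,2S)-1,3,3-trimethyl-4-oxo-2-(prop-2-en-1-yl)cyclohexyl 2-methylprop-2-enoate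
Product: 14 (5aS,9aS)-3,6,6,9a-tetramethyl-5a,8,9,9a-tetrahydro-1-benzoxepine-2,7(5H,6H)-dione
Conditions: RuCl2(H2IMes)(=CH-C6H4-2-O-i-Pr) (second-generation Hoveyda–Grubbs catalyst, 10 mol%), toluene (2 mM), 80 °C
Reagents that add atoms: none
Why: Ring-closing metathesis between the allyl terminus and the methacrylate, whose vicinal arms are gauche when both equatorial; ethene is lost and the seven-membered ring can only hold the Z C3=C4 alkene, the trans fusion being already fixed.

Step 8
Reactants: 14 (5aS,9aS)-3,6,6,9a-tetramethyl-5a,8,9,9a-tetrahydro-1-benzoxepine-2,7(5H,6H)-dione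
Product: 15 (5aS,7R,9aS)-7-hydroxy-3,6,6,9a-tetramethyl-5a,6,7,8,9,9a-hexahydro-1-benzoxepin-2(5H)-one (7-OH axial, cis to H-5a)
Conditions: LiBH(s-Bu)3 (1.1 equiv), THF, −78 °C; then H2O
Reagents that add atoms: none
Why: The bulky trialkylborohydride should attack the C7 ketone of the now locked trans-fused chair from the equatorial direction (axial approach meets axial H-5a and H-9), giving the axial alcohol as in 4,4-dimethyl-3-oxo decalin-type systems; ketone reduction should outpace attack on the trisubstituted unsaturated lactone at −78 °C.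

Step 9
Reactants: 15 (5aS,7R,9aS)-7-hydroxy-3,6,6,9a-tetramethyl-5a,6,7,8,9,9a-hexahydro-1-benzoxepin-2(5H)-one
Product: 16 (5aS,7S,9aS)-7-bromo-3,6,6,9a-tetramethyl-5a,6,7,8,9,9a-hexahydro-1-benzoxepin-2(5H)-one (Br equatorial)
Conditions: CBr4 (3 equiv), PPh3 (3 equiv), toluene, 0 → 60 °C
Reagents that add atoms: tetrabromomethane, BrC(Br)(Br)Br
Why: Appel reaction; bromide should displace the axial alkoxyphosphonium group from the open equatorial side with inversion, giving the equatorial 7S bromide.

Step 10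
Reactants: 16 (5aS,7S,9aS)-7-bromo-3,6,6,9a-tetramethyl-5a,6,7,8,9,9a-hexahydro-1-benzoxepin-2(5H)-one
Product: 17 (5aS,7S,9aS)-7-bromo-3,6,6,9a-tetramethyl-2-methylidene-2,5,5a,6,7,8,9,9a-octahydro-1-benzoxepine
Conditions: Cp2Ti(μ-CH2)(μ-Cl)AlMe2 (1.5 equiv), pyridine (cat.), THF/toluene, −40 → 0 °C; filtration through basic alumina, used crude
Reagents that add atoms: Tebbe reagent Cp2Ti(μ-CH2)(μ-Cl)AlMe2, C[Al-]1(C)C[Ti](C2C=CC=C2)(C2C=CC=C2)[Cl+]1
Why: Tebbe methylenation of the lactone carbonyl (titanium methylidene [2+2], then cycloreversion) should give the exocyclic enol ether without touching the secondary bromide.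

Step 11
Reactants: 17 (5aS,7S,9aS)-7-bromo-3,6,6,9a-tetramethyl-2-methylidene-2,5,5a,6,7,8,9,9a-octahydro-1-benzoxepine
Product: 19 [(2R,5aS,7S,9aS)-7-bromo-3,6,6,9a-tetramethyl-2,5,5a,6,7,8,9,9a-octahydro-1-benzoxepin-2-yl]methanol, via B-alkyl-9-BBN adduct 18 (not isolated)
Conditions: 9-BBN (2 equiv), THF, 0 °C → rt; then NaOH (aq), H2O2, 0 °C
Reagents that add atoms: hydrogen peroxide, OO; 9-borabicyclo[3.3.1]nonane, B1C2CCCC1CCC2 (boron stays only in 18)
Why: Hydroboration–oxidation of the exocyclic enol ether; boron should add to the terminal CH2 (β to oxygen) and hydrogen to C2 from the face opposite the axial 9a-methyl group that lies 1,3 across the ring oxygen, setting 2R with the CH2OH arm cis to that methyl, while the trisubstituted ring alkene is too hindered for 9-BBN.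

Step 12
Reactants: 19 [(2R,5aS,7S,9aS)-7-bromo-3,6,6,9a-tetramethyl-2,5,5a,6,7,8,9,9a-octahydro-1-benzoxepin-2-yl]methanol
Product: 20 palisadin B, (2R,5aS,7S,9aS)-7-bromo-2-(bromomethyl)-3,6,6,9a-tetramethyl-2,5,5a,6,7,8,9,9a-octahydro-1-benzoxepine
Conditions: CBr4, PPh3, CH2Cl2, 0 °C → rt
Reagents that add atoms: tetrabromomethane, BrC(Br)(Br)Br
Why: Appel bromination of the unhindered primary alcohol; no stereocentre is touched.

## Compound list

1 | prop-2-yn-1-ol | C#CCO | starting material
2 | 3-bromoprop-1-ene | C=CCBr | starting material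
3 | {[(E)-3-(dimethylalumanyl)-2-methylprop-2-en-1-yl]oxy}dimethylalumane | C[Al](C)OC/C(C)=C/[Al](C)C | intermediate
4 | (E)-2-methylhexa-2,5-dien-1-ol | OC/C(C)=C/CC=C | intermediate
5 | (E)-2-methylhexa-2,5-dienal | O=C/C(C)=C/CC=C | intermediate
6 | 4-methylpent-1-en-3-one | C=CC(=O)C(C)C | starting material
7 | triisopropyl[(4-methylpenta-1,3-dien-3-yl)oxy]silane | C=CC(O[Si](C(C)C)(C(C)C)C(C)C)=C(C)C | intermediate
8 | (1S,6S)-1,5,5-trimethyl-6-(prop-2-en-1-yl)-4-[(triisopropylsilyl)oxy]cyclohex-3-ene-1-carbaldehyde | C=CC[C@H]1C(C)(C)C(O[Si](C(C)C)(C(C)C)C(C)C)=CC[C@]1(C)C=O | intermediate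
9 | (1S,2R)-1,3,3-trimethyl-4-oxo-2-(prop-2-en-1-yl)cyclohexane-1-carbaldehyde | C=CC[C@H]1C(C)(C)C(=O)CC[C@]1(C)C=O | intermediate
10 | (1S,2S)-1,3,3-trimethyl-4-oxo-2-(prop-2-en-1-yl)cyclohexyl formate | C=CC[C@H]1C(C)(C)C(=O)CC[C@]1(C)OC=O | intermediate
11 | (3S,4S)-4-hydroxy-2,2,4-trimethyl-3-(prop-2-en-1-yl)cyclohexan-1-one | C=CC[C@H]1C(C)(C)C(=O)CC[C@]1(C)O | intermediate
12 | methacrylic anhydride | CC(=C)C(=O)OC(=O)C(C)=C | starting material
13 | (1S,2S)-1,3,3-trimethyl-4-oxo-2-(prop-2-en-1-yl)cyclohexyl 2-methylprop-2-enoate | C=CC[C@H]1C(C)(C)C(=O)CC[C@]1(C)OC(=O)C(C)=C | intermediate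
14 | (5aS,9aS)-3,6,6,9a-tetramethyl-5a,8,9,9a-tetrahydro-1-benzoxepine-2,7(5H,6H)-dione | CC1=CC[C@H]2C(C)(C)C(=O)CC[C@]2(C)OC1=O | intermediate
15 | (5aS,7R,9aS)-7-hydroxy-3,6,6,9a-tetramethyl-5a,6,7,8,9,9a-hexahydro-1-benzoxepin-2(5H)-one | CC1=CC[C@H]2C(C)(C)[C@H](O)CC[C@]2(C)OC1=O | intermediate
16 | (5aS,7S,9aS)-7-bromo-3,6,6,9a-tetramethyl-5a,6,7,8,9,9a-hexahydro-1-benzoxepin-2(5H)-one | CC1=CC[C@H]2C(C)(C)[C@@H](Br)CC[C@]2(C)OC1=O | intermediate
17 | (5aS,7S,9aS)-7-bromo-3,6,6,9a-tetramethyl-2-methylidene-2,5,5a,6,7,8,9,9a-octahydro-1-benzoxepine | CC1=CC[C@H]2C(C)(C)[C@@H](Br)CC[C@]2(C)OC1=C | intermediate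
18 | 9-{[(2S,5aS,7S,9aS)-7-bromo-3,6,6,9a-tetramethyl-2,5,5a,6,7,8,9,9a-octahydro-1-benzoxepin-2-yl]methyl}-9-borabicyclo[3.3.1]nonane | CC1=CC[C@H]2C(C)(C)[C@@H](Br)CC[C@]2(C)O[C@H]1CB1C2CCCC1CCC2 | intermediate
19 | [(2R,5aS,7S,9aS)-7-bromo-3,6,6,9a-tetramethyl-2,5,5a,6,7,8,9,9a-octahydro-1-benzoxepin-2-yl]methanol | CC1=CC[C@H]2C(C)(C)[C@@H](Br)CC[C@]2(C)O[C@H]1CO | intermediate
20 | palisadin B, (2R,5aS,7S,9aS)-7-bromo-2-(bromomethyl)-3,6,6,9a-tetramethyl-2,5,5a,6,7,8,9,9a-octahydro-1-benzoxepine | CC1=CC[C@H]2C(C)(C)[C@@H](Br)CC[C@]2(C)O[C@H]1CBr | target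

## Step count and risks

Total steps: 12. Longest linear sequence: 11 steps (steps 1, 2, 4–12).

**Step 4.** The fully substituted CMe2 terminus of 7 slows C5a–C6 bond formation, so that Mukaiyama-type 1,2-addition to the activated formyl group, catalyst stalling, or loss of enantiofacial discrimination in a loose, stepwise transition state may take over. The fallback sets out from 5 and 7 and comes back at 9. The two components are combined under an achiral Lewis acid (Me2AlCl, CH2Cl2, −40 °C, or the AlBr3/AlMe3 mixed Lewis acid used for hindered diene/dienophile pairs), which should give 8 as a racemate, that is, together with the enantiomeric cycloadduct F1. Acid hydrolysis then gives 9 together with the enantiomeric keto aldehyde F2. Condensation of the racemate with (1R,2R)-N,N′-dimethyl-1,2-diphenylethane-1,2-diamine (4 Å molecular sieves, Et2O, rt; only the aldehyde reacts) should give two diastereomeric imidazolidines, the aminal of 9 F3 and the aminal of ent-9 F4, to be separated by chromatography or crystallisation. Two-phase hydrolysis of F3 (1 M HCl/Et2O) should return enantiopure 9.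

**Step 9.** The neopentylic alkoxyphosphonium ion may ionise instead of undergoing SN2 displacement, leading to 1,2-methyl shift from C6 or elimination towards C8. The fallback sets out from 11 and comes back at 16, forming the C–Br bond by radical reduction instead of substitution. Compound 11 is condensed with hydrazine hydrate (EtOH, reflux) to the hydrazone F5. Oxidation with CuBr2 (cupric bromide) and LiOt-Bu in THF should convert it into the geminal dibromide F6. Acylation as in step 6 gives the dibromo methacrylate F7, and ring-closing metathesis as in step 7 gives the dibromo lactone F8. Bu3SnH (1 equiv) with Et3B/air in toluene at −78 °C should then remove one bromine in a radical chain; the α-bromo radical at C7 is expected to take hydrogen from the axial direction, anti to the axial C6 methyl, leaving the equatorial bromide 16.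

**Step 11.** Borane addition to the conformationally mobile dienyl ether has an early transition state and may show poor facial selectivity at C2, or may stray onto the conjugated diene. The fallback sets out from 17 and comes back at 20. NBS in MeOH/CH2Cl2 at −78 °C should add bromine to the exocyclic carbon and methanol to C2, giving the bromomethyl methyl ketal F9 (either C2 epimer). Et3SiH with BF3·OEt2 in CH2Cl2 at −78 °C ionises it to the ring oxocarbenium ion conjugated with C3=C4, and hydride delivery to C2 anti to the axial 9a-methyl should give 20 directly, which also makes step 12 unnecessary.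

## Further compounds

F1 | step 4 | (1R,6R)-1,5,5-trimethyl-6-(prop-2-en-1-yl)-4-[(triisopropylsilyl)oxy]cyclohex-3-ene-1-carbaldehyde (enantiomer of 8) | C=CC[C@@H]1C(C)(C)C(O[Si](C(C)C)(C(C)C)C(C)C)=CC[C@@]1(C)C=O
F2 | step 4 | (1R,2S)-1,3,3-trimethyl-4-oxo-2-(prop-2-en-1-yl)cyclohexane-1-carbaldehyde (enantiomer of 9) | C=CC[C@@H]1C(C)(C)C(=O)CC[C@@]1(C)C=O
F3 | step 4 | aminal of 9: (3R,4S)-4-[(4R,5R)-1,3-dimethyl-4,5-diphenylimidazolidin-2-yl]-2,2,4-trimethyl-3-(prop-2-en-1-yl)cyclohexan-1-one | C=CC[C@H]1C(C)(C)C(=O)CC[C@]1(C)C1N(C)[C@H](c2ccccc2)[C@@H](c2ccccc2)N1C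
F4 | step 4 | aminal of ent-9: (3S,4R)-4-[(4R,5R)-1,3-dimethyl-4,5-diphenylimidazolidin-2-yl]-2,2,4-trimethyl-3-(prop-2-en-1-yl)cyclohexan-1-one | C=CC[C@@H]1C(C)(C)C(=O)CC[C@@]1(C)C1N(C)[C@H](c2ccccc2)[C@@H](c2ccccc2)N1C
F5 | step 9 | hydrazone of 11: (1S,2S)-4-hydrazinylidene-1,3,3-trimethyl-2-(prop-2-en-1-yl)cyclohexan-1-ol | C=CC[C@H]1C(C)(C)C(=NN)CC[C@]1(C)O
F6 | step 9 | (1S,2S)-4,4-dibromo-1,3,3-trimethyl-2-(prop-2-en-1-yl)cyclohexan-1-ol | C=CC[C@H]1C(C)(C)C(Br)(Br)CC[C@]1(C)O
F7 | step 9 | (1S,2S)-4,4-dibromo-1,3,3-trimethyl-2-(prop-2-en-1-yl)cyclohexyl 2-methylprop-2-enoate | C=CC[C@H]1C(C)(C)C(Br)(Br)CC[C@]1(C)OC(=O)C(C)=C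
F8 | step 9 | (5aS,9aS)-7,7-dibromo-3,6,6,9a-tetramethyl-5a,6,7,8,9,9a-hexahydro-1-benzoxepin-2(5H)-one | CC1=CC[C@H]2C(C)(C)C(Br)(Br)CC[C@]2(C)OC1=O
F9 | step 11 | (5aS,7S,9aS)-7-bromo-2-(bromomethyl)-2-methoxy-3,6,6,9a-tetramethyl-2,5,5a,6,7,8,9,9a-octahydro-1-benzoxepine (either C2 epimer) | CC1=CC[C@H]2C(C)(C)[C@@H](Br)CC[C@]2(C)OC1(CBr)OC
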